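## Retrosynthetic overview

1. Furan–chain C–C bond: ester 3 from 3-bromofuran 1 and alkylzinc 2 (Negishi coupling), reduced to aldehyde 4. No ring is formed anywhere; the furan is bought.
2. Acceptor: thioacrylate 8 from 3-chloropropanoyl chloride 5 and ethanethiol 6 (through 7).
3. C2 stereocentre and C2–C3 bond (key step): a new amine-catalysed enantioselective Michael addition of 4 to 8 gives 9, which is oxidised in the same flask to acid 10.
4. Thioester 10 is reduced to aldehyde 11 (Fukuyama), so the two carbonyl ends are told apart without protecting groups.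
5. C5=C6 (Z): Still–Gennari olefination of 11 with phosphonate 14 (from 12 and 13) gives target 15.

Assumption: zinc reagent 2 is used as the commercial 0.5 M solution in THF, and 12 and 13 are catalogue compounds.

## Route

Step 1
Reactants: 1 3-bromofuran; 2 (5-ethoxy-5-oxopentyl)zinc bromide
Product: 3 ethyl 5-(furan-3-yl)pentanoate
Conditions: Pd(OAc)2 (2 mol%), SPhos (4 mol%), THF, 25 to 45 °C, 12 h
Reagents that add atoms: none
Why: Negishi sp2–sp3 cross-coupling; zerovalent palladium formed in the flask adds to the C–Br bond, the ester-bearing primary alkylzinc transmetalates, and the bulky biaryl phosphine makes reductive elimination faster than β-hydride elimination.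

Step 2
Reactants: 3 ethyl 5-(furan-3-yl)pentanoate
Product: 4 5-(furan-3-yl)pentanal
Conditions: i-Bu2AlH (1.05 equiv), CH2Cl2, −78 °C, 1 h; MeOH, then aq. KNaC4H4O6 (potassium sodium tartrate)
Reagents that add atoms: none
Why: partial reduction of an ester with diisobutylaluminium hydride; the tetrahedral aluminium hemiacetal is stable at −78 °C and gives the aldehyde only on work-up, and the furan is inert to the hydride.

Step 3
Reactants: 5 3-chloropropanoyl chloride; 6 ethanethiol
Product: 8 S-ethyl prop-2-enethioate, via chloro thioester 7 (not isolated)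
Conditions: pyridine (1.0 equiv), CH2Cl2, 0 °C, 1 h; then Et3N (1.3 equiv), 0 to 20 °C, 2 h; BHT (trace), distil
Reagents that add atoms: none
Why: S-acylation followed by E1cB β-elimination of HCl; the double bond is made only after all thiol has been consumed, which avoids thia-Michael addition to the acrylate.

Step 4
Reactants: 4 5-(furan-3-yl)pentanal; 8 S-ethyl prop-2-enethioate
Product: 10 (2R)-5-(ethylsulfanyl)-2-[3-(furan-3-yl)propyl]-5-oxopentanoic acid, via formyl thioester 9 (not isolated)
Conditions: (S)-2-[diphenyl(trimethylsilyloxy)methyl]pyrrolidine (10 mol%), ethyl 3,4-dihydroxybenzoate (20 mol%), 8 (2 equiv), toluene (2 M), 4 °C, 48 h; then t-BuOH/H2O, 2-methylbut-2-ene (30 equiv), NaH2PO4, NaClO2 (3 equiv), 0 °C, 1 h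
Reagents that add atoms: sodium chlorite NaClO2, [Na+].[O-]Cl=O
Why: Proposed new method: enamine-catalysed enantioselective Michael addition of a linear aldehyde to an S-alkyl thioacrylate, which forms the C2–C3 bond and sets the only stereocentre; the (S)-diarylprolinol silyl ether condenses with 4 to the (E)-anti-enamine whose Re face is blocked by the CPh2(OSiMe3) group, so the thioacrylate (a better acceptor than an acrylate because sulfur donates poorly into the carbonyl, and further activated by double hydrogen bonding from the catechol co-catalyst) is attacked from the Si face to give (4R)-9 after proton transfer and iminium hydrolysis, while the hindered amine does not cleave an S-alkyl thioester at 4 °C; the closest known reaction type is the diarylprolinol-ether/catechol-catalysed Michael addition of aldehydes to alkyl vinyl ketones (and to nitroethylene), and the α-branched aldehyde is oxidised at once in the same flask (Pinnick oxidation, with the alkene scavenging hypochlorous acid so that furan and thioester survive) before it can epimerise.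

Step 5
Reactants: 10 (2R)-5-(ethylsulfanyl)-2-[3-(furan-3-yl)propyl]-5-oxopentanoic acid
Product: 11 (2R)-2-[3-(furan-3-yl)propyl]-5-oxopentanoic acid
Conditions: Et3SiH (3 equiv), 10% Pd/C (5 mol%), acetone, 20 °C, 2 h; aqueous work-up
Reagents that add atoms: none
Why: Fukuyama reduction; palladium inserts into the acyl–sulfur bond and the silane delivers hydride, which stops cleanly at the aldehyde and leaves the carboxylic acid, the furan and the C2 stereocentre untouched.

Step 6
Reactants: 12 methyl 2-[bis(2,2,2-trifluoroethoxy)phosphoryl]acetate; 13 5-bromo-2-methylpent-2-ene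
Product: 14 methyl 2-[bis(2,2,2-trifluoroethoxy)phosphoryl]-6-methylhept-5-enoate (racemic)
Conditions: NaH (1.05 equiv), DMF, 0 °C; then 13 (1.0 equiv), NaI (10 mol%), 50 °C, 12 h
Reagents that add atoms: none
Why: SN2 C-alkylation of the soft, weakly basic phosphonoacetate anion with a primary bromide (iodide catalysis), with one equivalent of electrophile to limit dialkylation; the phosphonate stereocentre is lost in the next step.

Step 7
Reactants: 11 (2R)-2-[3-(furan-3-yl)propyl]-5-oxopentanoic acid; 14 methyl 2-[bis(2,2,2-trifluoroethoxy)phosphoryl]-6-methylhept-5-enoate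
Product: 15 (2R,5Z)-2-[3-(furan-3-yl)propyl]-6-(methoxycarbonyl)-10-methylundeca-5,9-dienoic acid
Conditions: 14 (2.3 equiv), KN(SiMe3)2 (2.2 equiv), 18-crown-6 (5 equiv), THF, −78 °C, 30 min; then 11, −78 °C, 3 h; aq. HCl to pH 3
Reagents that add atoms: none
Why: Still–Gennari variant of the Horner–Wadsworth–Emmons olefination; the trifluoroethyl phosphonate with a crown-ether-separated potassium ion eliminates faster than the adducts equilibrate, so the kinetic (Z)-enoate forms with the ester cis to the chain, while the first equivalent of phosphonate anion only deprotonates the acid, whose α-stereocentre is not acidic as the carboxylate.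

## Compound list

1 | 3-bromofuran | Brc1ccoc1 | starting material
2 | (5-ethoxy-5-oxopentyl)zinc bromide | CCOC(=O)CCCC[Zn]Br | starting material
3 | ethyl 5-(furan-3-yl)pentanoate | CCOC(=O)CCCCc1ccoc1 | intermediate
4 | 5-(furan-3-yl)pentanal | O=CCCCCc1ccoc1 | intermediate
5 | 3-chloropropanoyl chloride | O=C(Cl)CCCl | starting material
6 | ethanethiol | CCS | starting material
7 | S-ethyl 3-chloropropanethioate | CCSC(=O)CCCl | intermediate
8 | S-ethyl prop-2-enethioate | C=CC(=O)SCC | intermediate
9 | S-ethyl (4R)-4-formyl-7-(furan-3-yl)heptanethioate | CCSC(=O)CC[C@@H](CCCc1ccoc1)C=O | intermediate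
10 | (2R)-5-(ethylsulfanyl)-2-[3-(furan-3-yl)propyl]-5-oxopentanoic acid | CCSC(=O)CC[C@@H](CCCc1ccoc1)C(=O)O | intermediate
11 | (2R)-2-[3-(furan-3-yl)propyl]-5-oxopentanoic acid | O=CCC[C@@H](CCCc1ccoc1)C(=O)O | intermediate
12 | methyl 2-[bis(2,2,2-trifluoroethoxy)phosphoryl]acetate | COC(=O)CP(=O)(OCC(F)(F)F)OCC(F)(F)F | starting material
13 | 5-bromo-2-methylpent-2-ene | CC(C)=CCCBr | starting material
14 | methyl 2-[bis(2,2,2-trifluoroethoxy)phosphoryl]-6-methylhept-5-enoate (racemic) | COC(=O)C(CCC=C(C)C)P(=O)(OCC(F)(F)F)OCC(F)(F)F | intermediate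
15 | (2R,5Z)-2-[3-(furan-3-yl)propyl]-6-(methoxycarbonyl)-10-methylundeca-5,9-dienoic acid | COC(=O)/C(=C\CC[C@@H](CCCc1ccoc1)C(=O)O)CCC=C(C)C | target

## Step count and risks

Total steps: 7. Longest linear sequence: 5 (steps 1, 2, 4, 5, 7).

Steps most likely to fail:

Step 4 (the proposed new Michael addition). The thioacrylate may be too weak an acceptor for the enamine, so that self-aldol of 4 or slow acylation of the catalyst wins; the furan is also exposed to the chlorite stage. Fallback with known reaction types, setting out from 4 and coming back at 11: aldehyde 4 is added, under the established diphenylprolinol-ether/catechol enamine conditions for alkyl vinyl ketones, to the acrolein surrogate 4-hydroxy-4-methylpent-1-en-3-one F1 (made from 3-hydroxy-3-methylbutan-2-one, paraformaldehyde and i-Pr2NH·CF3CO2H). This gives (2R)-2-[3-(furan-3-yl)propyl]-6-hydroxy-6-methyl-5-oxoheptanal F2, and Pinnick oxidation then gives (2R)-2-[3-(furan-3-yl)propyl]-6-hydroxy-6-methyl-5-oxoheptanoic acid F3. NaBH4 reduces the ketone to (2R)-2-[3-(furan-3-yl)propyl]-5,6-dihydroxy-6-methylheptanoic acid F4 (both C5 epimers), and NaIO4 cleaves the diol to 11, so that 8, 9 and 10 are not needed.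

Step 5 (Fukuyama reduction). Sulfur may poison the Pd/C, and the free acid may slow the reaction. Fallback, setting out from 10 and coming back at 11: thioester 10 is reduced past the aldehyde with NaBH4 (EtOH/THF, 0 °C; the carboxylate is untouched) to (2R)-2-[3-(furan-3-yl)propyl]-5-hydroxypentanoic acid F5. F5 is kept as its triethylammonium salt to prevent lactonisation and is oxidised with SO3·pyridine/DMSO/Et3N (Parikh–Doering) to 11.

Step 7 (Still–Gennari olefination). The Z/E ratio may drop with the α-branched phosphonate and a substrate that carries a carboxylate. Fallback, setting out from 11 and coming back at 15: 11 is condensed (KOt-Bu, 18-crown-6, THF, −78 °C) with methyl 2-[bis(2,2,2-trifluoroethoxy)phosphoryl]-2-bromoacetate F6, made from 12 by deprotonation and bromination with N-bromosuccinimide. This gives the (E)-α-bromo enoate (2R,5E)-6-bromo-2-[3-(furan-3-yl)propyl]-7-methoxy-7-oxohept-5-enoic acid F7, in which the ester is already cis to the chain. Negishi coupling of F7 with (4-methylpent-3-en-1-yl)zinc bromide F8 (from 13 and Zn dust; 3 equiv, one is consumed by the acid) under Pd(OAc)2/SPhos replaces bromine with retention and gives 15.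

## Further compounds

F1 | step 4 | 4-hydroxy-4-methylpent-1-en-3-one | C=CC(=O)C(C)(C)O
F2 | step 4 | (2R)-2-[3-(furan-3-yl)propyl]-6-hydroxy-6-methyl-5-oxoheptanal | CC(C)(O)C(=O)CC[C@@H](CCCc1ccoc1)C=O
F3 | step 4 | (2R)-2-[3-(furan-3-yl)propyl]-6-hydroxy-6-methyl-5-oxoheptanoic acid | CC(C)(O)C(=O)CC[C@@H](CCCc1ccoc1)C(=O)O
F4 | step 4 | (2R)-2-[3-(furan-3-yl)propyl]-5,6-dihydroxy-6-methylheptanoic acid (C5 epimers) | CC(C)(O)C(O)CC[C@@H](CCCc1ccoc1)C(=O)O
F5 | step 5 | (2R)-2-[3-(furan-3-yl)propyl]-5-hydroxypentanoic acid | OCCC[C@@H](CCCc1ccoc1)C(=O)O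
F6 | step 7 | methyl 2-[bis(2,2,2-trifluoroethoxy)phosphoryl]-2-bromoacetate | COC(=O)C(Br)P(=O)(OCC(F)(F)F)OCC(F)(F)F
F7 | step 7 | (2R,5E)-6-bromo-2-[3-(furan-3-yl)propyl]-7-methoxy-7-oxohept-5-enoic acid | COC(=O)/C(Br)=C\CC[C@@H](CCCc1ccoc1)C(=O)O
F8 | step 7 | (4-methylpent-3-en-1-yl)zinc bromide | CC(C)=CCC[Zn]Br
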